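## Structural features

Compound 25 is a trans-fused decalin of the eudesmane type. Ring A (C1–C5, C10) holds the C3=C4 alkene with its methyl on C4, ring B (C5–C10) carries the isopropenyl group at C7, and the rings share the C5–C10 bond. Six stereocentres are present, five of them contiguous around the quaternary C10 (C9, C10, C1, C2 and C5). O1 and O2 lie on the face of C14; H5, O9 and the C7 isopropenyl group lie on the other face, so O9 and the isopropenyl group are syn-axial on ring B. The four oxygens are in four different states: a tiglate on O1, an allylic acetate on O2, an acetate on the hindered axial O9, and a free neopentyl primary alcohol at C14. Because O1/O2 are cis-vicinal and O14 is 1,3 to O1 and O9, acyl migration is the main fragility, together with the allylic acetate, the conjugated tiglate and the reducible 1,1-disubstituted alkene. The real difficulty is the oxidised angular carbon on a fully substituted centre flanked by two oxygenated carbons, and the differentiation of four hydroxyls. The key step exploits that C14 is a primary carbon on C10, γ to O1, and that O1 is equatorial on ring A and gauche to axial C14. A silicon atom on O1 therefore reaches a C14–H bond through a five-membered O1–Si–C14–C10–C1 ring, whereas the other γ-hydrogens (H9, a hindered acetoxy-bearing methine; H5, anti to O1) do not compete. With C14 carried as a methyl group, ring B with C7, C9 (as carbonyl), C10 and C14 maps onto (S)-carvone.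

## Logic of the disconnections

25 ⇒ 24 ⇒ 21 + 22 ⇒ 20. The Si–O14 bond of 24, the acyl–O1 bond of the tiglate and the Si–O14 bond of 21 are cut in turn. The free C14–OH, to which the O1 ester could migrate, is thereby unveiled last and under slightly acidic fluoride conditions. The gain is that 20 is a plain 1,14-diol. The forward steps must silylate the primary over the secondary hydroxyl and acylate the crowded C1–OH without moving the O2 acetate.

20 ⇒ 19. The C14–O bond is traced back to a C14–Si bond. This turns the diol into a cyclic siloxane in which O1 and C14 are tied together. The oxidation must spare two acetates and two alkenes.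

19 ⇒ 18 (key step). The C14–Si bond is cut, which reveals an unfunctionalised angular methyl group and an Si–H ether on O1. This removes all functionality from C14, so the methyl group of 1 can serve as C14. The forward step must select a primary C–H bond over H9 and must leave both alkenes untouched.

18 ⇒ 16 + 17 ⇒ 13. The Si–O1 bond and the two acetyl–O bonds at O2 and O9 are cut. 13 is a triol without protecting groups. The demand is that O1 alone stays free; this is met by tying O1/O2 into a cyclic orthoester that opens to the axial O2 ester.

13 ⇒ 12 ⇒ 11. The C9–H bond is cut (back to the ketone), then the Si–O1 bond of a silyl ether. The C9 carbinol centre, whose oxygen must be axial and syn to the isopropenyl group, becomes a carbonyl. The reduction must deliver hydride from the C14 face, which the free O1 hydroxyl directs.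

11 ⇒ 10. The C3=C4 double bond is cut. Ring A is reduced to a vinyl carbinol branch on C10 and an isopropenyl branch on C5 of a cyclohexanone. The forward metathesis must form a trisubstituted alkene and must not engage the C7 isopropenyl group.

10 ⇒ 8 + 9, then 8 ⇒ 7 ⇒ 6 ⇒ 5. The C2–C3 bond is cut, then the oxidation level at C2 and the two protecting groups are adjusted. This leaves a simple aldol adduct. The addition must give the 1,2-anti (Felkin–Anh) product, which becomes the cis-1,2 relationship of ring A.

5 ⇒ 1 + 2 + 3 (through 4). The C4–C5 and C1–C10 bonds are cut. All carbons of 18 except C3 are thus assembled in one operation from commercial materials, and C5, C10 and C1 are set relative to C7 of 1. The conjugate addition must come anti to the isopropenyl group, and the aldol must proceed anti to the new C5 substituent through a closed transition structure.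

## Other disconnections considered

Alternative 1: The cut is through C5–C6 and C9–C10 of ring B. In the forward sense the silyloxydiene A3 would add to the ester-bearing double bond of quinone A2 under a chiral oxazaborolidinium Lewis acid to give the cis-fused endo adduct A1.
- In its favour: one catalytic step would form ring B, the quaternary C10 and the C9 oxygen with the correct mutual relationship. C14 arrives at the carboxyl oxidation level, so no C–H oxidation is needed; on this point it is better than the chosen plan. Absolute configuration from a catalyst rather than the chiral pool is an equal.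
- Against it here: A1 is cis-fused, so C5 must be epimerised. C7 carries no substituent, and an axial isopropenyl group syn to O9 would have to be placed on an unactivated alkene carbon. The C1 and C4 carbonyls must be told apart, the C4 methyl and the C3=C4 alkene installed, and O2 introduced.
- Comparison: structurally A1 matches C9, C10 and C14 better, while the chosen plan receives C5, C7 and C10 from 1. Mechanistically the cycloaddition is as well founded as the conjugate addition–aldol (equal), but the later C7 functionalisation has no comparably reliable basis. The sequence after A1 is expected to be clearly longer than the ten steps that lead to 18.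

Alternative 2: The cut is through C7–C8 and the lactone bond O9–C11. In the forward sense the ester enolate of epoxy ester A5 would open the terminal epoxide carbon C8, closing ring B, and the C9 alkoxide would then lactonise to A4.
- In its favour: the C14 oxygen is present from the start (better). Lactone formation locks the syn relationship of the C7 carbon and O9, which is exactly the strained arrangement of 25 (equal to the directed reduction of the chosen plan). O9, O14 and O1/O2 emerge already differentiated (better).
- Against it here: the enolate must attack the distal epoxide carbon (endo mode). The proximal carbon is neopentyl, which helps, but the collinear geometry in a trans-decalin-forming transition structure is demanding. A5 is a fully substituted ring A with four stereocentres, including the quaternary C10, and must be made without help from the chiral pool. Converting the lactone carbon into an isopropenyl group needs several steps and a dehydration whose regiochemistry is uncertain. The acetonide must later be turned into one tiglate and one acetate, which is the same differentiation problem as in the chosen plan.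
- Comparison: both key steps rest on known reactivity (equal), and Alternative 2 handles C14 and O9 better. The chosen plan is expected to be markedly shorter, because ring B with C7 comes ready-made in 1.

Alternative 3: The cut is through C6–C7 and C5–C10, in the biosynthetic direction. A magnesium-dependent sesquiterpene synthase would fold the diphosphate A7 into the diene A6.
- In its favour: the whole carbon skeleton with C5, C7, C10 and both alkenes is made in one step. This is better than the six steps the chosen plan needs for the decalin; enzymatic stereocontrol is equal or better; fermentation scales well.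
- Against it here: A6 contains no oxygen. Four site- and face-selective oxidations (C1, C2, C9, C14) would be required, and only C2 is activated. The C14 methyl has no directing group until O1 is in place, so the hardest problem of 25 is untouched. The synthase would also have to give the antipode that matches 25 and little else.
- Comparison: the alternative wins for the skeleton. The chosen plan wins for oxygenation, because it starts with the C9 oxygen, adds O1 and O2 together with C–C bonds, and needs a single, directed C–H oxidation.

Key step: step 11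

Remark: eudesmane numbering of 25 is used for every intermediate. α and β refer to the skeleton in its usual orientation, in which C14, O1 and O2 are α and H5, O9 and the C7 isopropenyl group are β.
Remark: the structures of 18 and 19 were checked centre by centre against 25 and agree with it, so they are used unchanged. Three design choices follow from that check and from the risk analysis: ring A is closed by metathesis at C3=C4; the isopropenyl group is carried unmasked (a hydrochloride would not be eliminated cleanly at the end); and the free O1–H of 16 is released by an orthoester opening, not by a protecting group.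
Assumption: 2 and 9 are bought as THF solutions and 3 as such.

Step 1
Reactants: 1 (S)-carvone; 2 isopropenylmagnesium bromide; 3 (4-methoxybenzyloxy)acetaldehyde
Product: 5 (2S,3R,5S)-2-[(1R)-1-hydroxy-2-(4-methoxybenzyloxy)ethyl]-2-methyl-3,5-di(prop-1-en-2-yl)cyclohexan-1-one, via bromomagnesium enolate 4 (not isolated)
Conditions: 2 (1.5 equiv), CuBr·SMe2 (10 mol%), THF, −78 to −40 °C; then 3, −78 °C; aq. NH4Cl
Reagents that add atoms: none
Why: Copper-catalysed 1,4-addition of the alkenyl Grignard reagent occurs anti to the C7 isopropenyl group and sets C5. Enolate 4 then adds to 3 in a tandem aldol reaction on the face anti to the new C5 substituent, which sets C10 with C14 cis to C4. A closed Zimmerman–Traxler chair with the aldehyde side chain equatorial and the enolate methyl (cis to the enolate oxygen) axial places O1 syn to C14 and sets C1.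

Step 2
Reactants: 5 aldol adduct
Product: 6 (2S,3R,5S)-2-[(1R)-2-(4-methoxybenzyloxy)-1-(triethylsilyloxy)ethyl]-2-methyl-3,5-di(prop-1-en-2-yl)cyclohexan-1-one
Conditions: TESOTf (1.3 equiv), 2,6-lutidine, CH2Cl2, −78 to 0 °C
Reagents that add atoms: triethylsilyl trifluoromethanesulfonate CC[Si](CC)(CC)OS(=O)(=O)C(F)(F)F
Why: Silyl triflate silylation of a hindered secondary alcohol. The silyl ether blocks retro-aldol cleavage and provides the non-chelating α-oxygen substituent needed in step 5.

Step 3
Reactants: 6 silyl ether
Product: 7 (2S,3R,5S)-2-[(1R)-2-hydroxy-1-(triethylsilyloxy)ethyl]-2-methyl-3,5-di(prop-1-en-2-yl)cyclohexan-1-one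
Conditions: DDQ (1.3 equiv), CH2Cl2/pH 7 buffer (10:1), 0 °C
Reagents that add atoms: none
Why: Oxidative cleavage of the 4-methoxybenzyl ether by DDQ through the benzylic oxocarbenium ion, which water hydrolyses. The silyl ether, the ketone and the 1,1-disubstituted alkenes are inert.

Step 4
Reactants: 7 primary alcohol
Product: 8 (2R)-2-[(1S,2R,4S)-1-methyl-6-oxo-2,4-di(prop-1-en-2-yl)cyclohexyl]-2-(triethylsilyloxy)acetaldehyde
Conditions: Dess–Martin periodinane (1.3 equiv), CH2Cl2, 0 °C to rt
Reagents that add atoms: none
Why: Dess–Martin oxidation of a primary alcohol to the aldehyde under non-basic conditions, so the α-silyloxy centre C1 is not epimerised. The aldehyde is used directly.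

Step 5
Reactants: 8 aldehyde; 9 vinylmagnesium bromide
Product: 10 (2S,3R,5S)-2-[(1R,2S)-2-hydroxy-1-(triethylsilyloxy)but-3-en-1-yl]-2-methyl-3,5-di(prop-1-en-2-yl)cyclohexan-1-one
Conditions: 9 (1.2 equiv), THF, −78 °C; aq. NH4Cl at −78 °C
Reagents that add atoms: none
Why: Grignard addition to the aldehyde, which reacts far faster than the α-quaternary C9 ketone at −78 °C. In the polar Felkin–Anh arrangement the silyloxy group is anti to the incoming nucleophile and the approach passes H1, giving the 1,2-anti product; this is the cis-1,2 relationship of ring A and sets C2.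

Step 6
Reactants: 10 allylic alcohol
Product: 11 2α-hydroxy-1α-(triethylsilyloxy)-5βH,7αH,10α-eudesma-3,11-dien-9-one
Conditions: second-generation Grubbs catalyst (H2IMes)(PCy3)Cl2Ru=CHPh (5 mol%), CH2Cl2 (5 mM), 40 °C
Reagents that add atoms: none
Why: Ring-closing metathesis: the ruthenium alkylidene forms at the monosubstituted vinyl group and closes the six-membered ring onto the neighbouring C4 isopropenyl group, whereas closure onto the C7 isopropenyl group would need a bridged eight-membered ring. No stereocentre changes, and any O2–C9 hemiketal of 10 is in equilibrium with the open form and cannot exist in 11, where C2 and C9 are antiperiplanar about C1–C10.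

Step 7
Reactants: 11 silyl ether
Product: 12 1α,2α-dihydroxy-5βH,7αH,10α-eudesma-3,11-dien-9-one
Conditions: HF·pyridine, pyridine, THF, 0 °C to rt
Reagents that add atoms: none
Why: Fluoride-mediated cleavage of the triethylsilyl ether under slightly acidic conditions, under which the β-hydroxy ketone does not undergo retro-aldol cleavage and the allylic alcohol does not ionise.

Step 8
Reactants: 12 diol ketone
Product: 13 5βH,7αH,10α-eudesma-3,11-diene-1α,2α,9β-triol
Conditions: Me4NBH(OAc)3 (5 equiv), MeCN/AcOH (1:1), −20 °C to rt
Reagents that add atoms: none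
Why: Hydroxyl-directed (Evans–Saksena) reduction: O1, equatorial on ring A and gauche to both C14 and C9, binds boron and hands the hydride to the C14 face of the C9 carbonyl through a chair-like six-membered transition structure. The new C9 alcohol is axial, anti to C14 and 1,3-anti to O1, which sets C9.

Step 9
Reactants: 13 triol
Product: 16 2α,9β-diacetoxy-5βH,7αH,10α-eudesma-3,11-dien-1α-ol, via cyclic 1,2-orthoacetate 14 (not isolated), via 9-O-acetyl cyclic orthoacetate 15 (not isolated)
Conditions: MeC(OMe)3 (1.5 equiv), CSA (5 mol%), CH2Cl2, rt; then Et3N, Ac2O, DMAP, rt to 40 °C; concentrate; then AcOH/H2O (4:1), rt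
Reagents that add atoms: trimethyl orthoacetate COC(C)(OC)OC; acetic anhydride CC(=O)OC(C)=O; water O
Why: The cis-1,2-diol is tied up as a cyclic orthoacetate, the remaining O9 is acetylated under DMAP catalysis, and mild acid hydrolysis opens the orthoester through its hemiorthoester, which collapses to the axial ester and the equatorial alcohol. O2 is axial and O1 equatorial, so the acetate ends on O2 and O1 is left free without a protecting group.

Step 10
Reactants: 16 hydroxy diacetate; 17 diethylsilane
Product: 18 2α,9β-diacetoxy-1α-(diethylsilyloxy)-5βH,7αH,10α-eudesma-3,11-diene (one Si–H retained)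
Conditions: 17 (1.5 equiv), [Ir(cod)OMe]2 (0.5 mol%), THF, rt; volatiles removed, used crude
Reagents that add atoms: none
Why: Iridium-catalysed dehydrogenative coupling of the alcohol with the dihydrosilane gives the (hydrido)silyl ether under neutral conditions, so the O2 acetate cannot migrate. Excess 17 is removed in vacuo and the moisture-sensitive 18 is used without chromatography.

Step 11
Reactants: 18 (hydrido)silyl ether
Product: 19 oxasilolane: 2α,9β-diacetoxy-1α,14-(diethylsilanediyl)oxy-bridged 5βH,7αH,10α-eudesma-3,11-diene (ring O1–Si–C14–C10–C1)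
Conditions: [Ir(cod)OMe]2 (2 mol%), 3,4,7,8-tetramethyl-1,10-phenanthroline (5 mol%), norbornene (2 equiv), THF, 80 °C, sealed tube
Reagents that add atoms: none
Why: The Si–H bond of 18 adds to the phenanthroline-ligated iridium centre and norbornene takes up the hydrogen, leaving a trivalent iridium silyl species that holds the substrate through the Si–O1 tether. A C14–H bond is then cleaved within a six-membered iridacycle (Ir–Si–O1–C1–C10–C14) and C–Si reductive elimination closes the five-membered 1-oxa-2-silacyclopentane; the ring is closed by C14–Si bond formation and not by a nucleophilic closure. The closest known reaction type is the iridium-catalysed, hydroxyl-directed γ-silylation of primary C–H bonds through (hydrido)silyl ethers. No stereocentre is formed; the fixed configurations at C1 and C10 put O1 equatorial and gauche to the axial C14, so the tether spans them without strain. The step needs C14–H to be chosen over the other γ-hydrogens: H9 is a hindered, acetoxy-bearing methine and the catalyst strongly prefers primary C–H bonds, H5 is anti to O1 and out of reach, and H2 would require a four-membered ring. It also needs both alkenes to survive: norbornene in excess is by far the better hydrogen acceptor, the tethered Si–H cannot reach C3=C4 because O1 is equatorial, and the isopropenyl group is remote and 1,1-disubstituted. The acetates are spectators under these neutral conditions.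

Step 12
Reactants: 19 oxasilolane
Product: 20 2α,9β-diacetoxy-5βH,7αH,10α-eudesma-3,11-diene-1α,14-diol
Conditions: 30% H2O2, KF, KHCO3, THF/MeOH (1:1), 0 °C to rt; pH 7 work-up
Reagents that add atoms: hydrogen peroxide OO
Why: Tamao–Fleming oxidation: fluoride and peroxide form a pentacoordinate silicon peroxide, C14 migrates from silicon to oxygen with retention, and hydrolysis of the Si–O bonds frees both hydroxyls. Bicarbonate buffering, low temperature and a short reaction time are chosen to keep the acetates in place.

Step 13
Reactants: 20 diol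
Product: 21 2α,9β-diacetoxy-14-(tert-butyldimethylsilyloxy)-5βH,7αH,10α-eudesma-3,11-dien-1α-ol
Conditions: TBSCl (1.2 equiv), imidazole, CH2Cl2, 0 °C
Reagents that add atoms: tert-butyldimethylsilyl chloride CC(C)(C)[Si](C)(C)Cl
Why: Silylation with the bulky chlorosilane is selective for the primary C14–OH over the secondary C1–OH, which is flanked by C10 and the O2 acetate.

Step 14
Reactants: 21 silyl ether alcohol; 22 tiglic acid
Product: 24 2α,9β-diacetoxy-14-(tert-butyldimethylsilyloxy)-5βH,7αH,10α-eudesma-3,11-dien-1α-yl (E)-2-methylbut-2-enoate, via tiglic 2,4,6-trichlorobenzoic anhydride 23 (not isolated)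
Conditions: 22, 2,4,6-trichlorobenzoyl chloride, Et3N, toluene, rt; then 21, DMAP, toluene, 60 °C
Reagents that add atoms: none
Why: Yamaguchi esterification: mixed anhydride 23 passes the tigloyl group to DMAP and the acylpyridinium ion acylates the hindered equatorial C1–OH. The (E)-geometry is the stable one and is retained.

Step 15
Reactants: 24 silyl ether
Product: 25 (1R,2S,5R,7S,9S,10S)-2,9-diacetoxy-14-hydroxyeudesma-3,11-dien-1-yl (E)-2-methylbut-2-enoate (CNP0267061.1)
Conditions: HF·pyridine, pyridine, THF, 0 °C to rt
Reagents that add atoms: none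
Why: Fluoride cleaves the primary silyl ether under slightly acidic, buffered conditions, under which neither the tiglate nor the acetates migrate to the freed C14–OH.

## Compound list

1 | (S)-carvone | CC1=CC[C@@H](CC1=O)C(C)=C | starting material
2 | isopropenylmagnesium bromide | C=C(C)[Mg]Br | starting material
3 | (4-methoxybenzyloxy)acetaldehyde | COc1ccc(COCC=O)cc1 | starting material
4 | bromomagnesium (3R,5S)-2-methyl-3,5-di(prop-1-en-2-yl)cyclohex-1-en-1-olate (not isolated) | C=C(C)[C@@H]1CC(O[Mg]Br)=C(C)[C@H](C1)C(C)=C | intermediate
5 | (2S,3R,5S)-2-[(1R)-1-hydroxy-2-(4-methoxybenzyloxy)ethyl]-2-methyl-3,5-di(prop-1-en-2-yl)cyclohexan-1-one | C=C(C)[C@@H]1CC(=O)[C@](C)([C@@H](O)COCc2ccc(OC)cc2)[C@H](C1)C(C)=C | intermediate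
6 | (2S,3R,5S)-2-[(1R)-2-(4-methoxybenzyloxy)-1-(triethylsilyloxy)ethyl]-2-methyl-3,5-di(prop-1-en-2-yl)cyclohexan-1-one | C=C(C)[C@@H]1CC(=O)[C@](C)([C@@H](O[Si](CC)(CC)CC)COCc2ccc(OC)cc2)[C@H](C1)C(C)=C | intermediate
7 | (2S,3R,5S)-2-[(1R)-2-hydroxy-1-(triethylsilyloxy)ethyl]-2-methyl-3,5-di(prop-1-en-2-yl)cyclohexan-1-one | C=C(C)[C@@H]1CC(=O)[C@](C)([C@@H](O[Si](CC)(CC)CC)CO)[C@H](C1)C(C)=C | intermediate
8 | (2R)-2-[(1S,2R,4S)-1-methyl-6-oxo-2,4-di(prop-1-en-2-yl)cyclohexyl]-2-(triethylsilyloxy)acetaldehyde | C=C(C)[C@@H]1CC(=O)[C@](C)([C@@H](O[Si](CC)(CC)CC)C=O)[C@H](C1)C(C)=C | intermediate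
9 | vinylmagnesium bromide | C=C[Mg]Br | starting material
10 | (2S,3R,5S)-2-[(1R,2S)-2-hydroxy-1-(triethylsilyloxy)but-3-en-1-yl]-2-methyl-3,5-di(prop-1-en-2-yl)cyclohexan-1-one | C=C(C)[C@@H]1CC(=O)[C@](C)([C@@H](O[Si](CC)(CC)CC)[C@@H](O)C=C)[C@H](C1)C(C)=C | intermediate
11 | 2α-hydroxy-1α-(triethylsilyloxy)-5βH,7αH,10α-eudesma-3,11-dien-9-one | C=C(C)[C@@H]1CC(=O)[C@@]2(C)[C@H](C1)C(C)=C[C@H](O)[C@@H]2O[Si](CC)(CC)CC | intermediate
12 | 1α,2α-dihydroxy-5βH,7αH,10α-eudesma-3,11-dien-9-one | C=C(C)[C@@H]1CC(=O)[C@@]2(C)[C@H](C1)C(C)=C[C@H](O)[C@@H]2O | intermediate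
13 | 5βH,7αH,10α-eudesma-3,11-diene-1α,2α,9β-triol | C=C(C)[C@@H]1C[C@H](O)[C@@]2(C)[C@H](C1)C(C)=C[C@H](O)[C@@H]2O | intermediate
14 | 1α,2α-O-(1-methoxyethylidene) orthoester of 13 (not isolated; orthoester carbon unassigned) | C=C(C)[C@@H]1C[C@H](O)[C@@]2(C)[C@H](C1)C(C)=C[C@@H]3OC(C)(OC)O[C@H]23 | intermediate
15 | 9β-acetate of 14 (not isolated) | C=C(C)[C@@H]1C[C@H](OC(C)=O)[C@@]2(C)[C@H](C1)C(C)=C[C@@H]3OC(C)(OC)O[C@H]23 | intermediate
16 | 2α,9β-diacetoxy-5βH,7αH,10α-eudesma-3,11-dien-1α-ol | C=C(C)[C@@H]1C[C@H](OC(C)=O)[C@@]2(C)[C@H](C1)C(C)=C[C@H](OC(C)=O)[C@@H]2O | intermediate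
17 | diethylsilane | CC[SiH2]CC | starting material
18 | 2α,9β-diacetoxy-1α-(diethylsilyloxy)-5βH,7αH,10α-eudesma-3,11-diene (key-step precursor) | C=C(C)[C@@H]1C[C@H](OC(C)=O)[C@@]2(C)[C@H](C1)C(C)=C[C@H](OC(C)=O)[C@@H]2O[SiH](CC)CC | intermediate
19 | oxasilolane bridging O1 and C14 through SiEt2 (key-step product) | C=C(C)[C@@H]1C[C@H](OC(C)=O)[C@@]2(C3)[C@H](C1)C(C)=C[C@H](OC(C)=O)[C@@H]2O[Si]3(CC)CC | intermediate
20 | 2α,9β-diacetoxy-5βH,7αH,10α-eudesma-3,11-diene-1α,14-diol | C=C(C)[C@@H]1C[C@H](OC(C)=O)[C@@]2(CO)[C@H](C1)C(C)=C[C@H](OC(C)=O)[C@@H]2O | intermediate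
21 | 2α,9β-diacetoxy-14-(tert-butyldimethylsilyloxy)-5βH,7αH,10α-eudesma-3,11-dien-1α-ol | C=C(C)[C@@H]1C[C@H](OC(C)=O)[C@@]2(CO[Si](C)(C)C(C)(C)C)[C@H](C1)C(C)=C[C@H](OC(C)=O)[C@@H]2O | intermediate
22 | tiglic acid | C/C=C(\C)C(=O)O | starting material
23 | tiglic 2,4,6-trichlorobenzoic anhydride (not isolated) | C/C=C(\C)C(=O)OC(=O)c1c(Cl)cc(Cl)cc1Cl | intermediate
24 | 2α,9β-diacetoxy-14-(tert-butyldimethylsilyloxy)-5βH,7αH,10α-eudesma-3,11-dien-1α-yl (E)-2-methylbut-2-enoate | C=C(C)[C@@H]1C[C@H](OC(C)=O)[C@@]2(CO[Si](C)(C)C(C)(C)C)[C@H](C1)C(C)=C[C@H](OC(C)=O)[C@@H]2OC(=O)/C(C)=C/C | intermediate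
25 | (1R,2S,5R,7S,9S,10S)-2,9-diacetoxy-14-hydroxyeudesma-3,11-dien-1-yl (E)-2-methylbut-2-enoate | C=C(C)[C@@H]1C[C@H](OC(C)=O)[C@@]2(CO)[C@H](C1)C(C)=C[C@H](OC(C)=O)[C@@H]2OC(=O)/C(C)=C/C | target

## Step count and least certain steps

Total step count: 15. Longest linear sequence: 15 steps from 1 (the route is fully linear).

**Step 11 (key step).** Most likely to go wrong: hydrogenation or isomerisation of the isopropenyl group by iridium hydrides once norbornene runs low, and slow C–H cleavage because the axial O2 acetate crowds C14. The fallback uses no silane and no metal hydride; it sets out from 16 and comes back at 20. Dess–Martin oxidation of 16 would give the 1-ketone F7, and NH2OH·HCl/NaOAc the oxime F8 (hydroxyl anti to C10). Heating F8 with Pd(OAc)2 (cat.) and PhI(OAc)2 in AcOH/Ac2O forms the O-acetyl oxime in situ; it directs divalent palladium into a C14–H bond through a five-membered palladacycle, and oxidation should deliver the 14-acetoxy O-acetyl oxime F9. NaHSO3 in aqueous ethanol would return the 14-acetoxy ketone F10. NaBH4/CeCl3·7H2O should attack anti to C14 and give the equatorial alcohol F11. Lipase-mediated hydrolysis of the primary acetate at pH 7 would then lead to 20.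

**Step 1.** Most likely to go wrong: erosion of selectivity at C1 through boat or open transition structures of the tetrasubstituted enolate, and retro-aldol cleavage of the hindered aldolate. The fallback sets out from 4 and comes back at 5. Trapping 4 with monomeric formaldehyde would give the hydroxymethyl ketone F1, and Dess–Martin oxidation the keto aldehyde F2. MgBr2·OEt2 chelates the two carbonyl oxygens of F2. [(4-Methoxybenzyloxy)methyl]lithium (from the tributylstannane and n-BuLi) should then add at −78 °C to the aldehyde from the face of the C14 methyl group, the smaller flank of the chelate, which corresponds to the C1 configuration of 5.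

**Step 5.** Most likely to go wrong: poor facial selectivity, because chelation of magnesium by the silyloxy group competes with the Felkin–Anh mode, and some attack at the C9 ketone. The fallback sets out from 10, taken as the C2-epimer mixture through steps 6 to 8, so that 13 is accompanied by its C2 epimer, the 1α,2β,9β-triol F3. MnO2 oxidises only the allylic alcohol of both epimers and would converge them on the enone F4. NaBH4/CeCl3·7H2O at −78 °C should deliver hydride anti to the syn-axial C14, which returns the route to 13.

**Step 9.** Most likely to go wrong: opening of the orthoester with the opposite regiochemistry, acetyl migration from O2 to O1 in the acidic medium, and incomplete acetylation of the crowded O9. The fallback sets out from 11 and comes back at 16, replacing steps 7 to 9. LiBH(s-Bu)3 in THF at −78 °C would reduce the C9 ketone by equatorial attack, the axial path being blocked by the syn-axial isopropenyl group, to give the 1-O-silyl 2,9-diol F5. Ac2O/DMAP/pyridine would give the diacetate F6, and HF·pyridine would release O1 to give 16.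

**Step 12.** Most likely to go wrong: loss of an acetate by hydroperoxide or base, and acetyl migration from O2 to O1 as soon as O1 is free. The fallback sets out from 19 and comes back at 21. Oxidation under deliberately methanolytic conditions (H2O2, KF, K2CO3, MeOH, 40 °C) would give the tetraol F12, and TBSCl/imidazole the 14-silyl ether F13. The orthoacetate sequence of step 9 would then pass through the cyclic orthoacetate F14 and its 9-acetate F15, and a brief treatment with aqueous AcOH would give 21.

**Step 14.** Most likely to go wrong: slow acylation of the crowded C1–OH by the α-branched conjugated acyl donor, with base-induced acetyl migration from O2 to O1 during prolonged heating. The fallback sets out from 21 and comes back at 24. The small and reactive 2-(diethoxyphosphoryl)propanoic acid (DCC, DMAP, 0 °C) would give the phosphonate ester F16. A Horner–Wadsworth–Emmons reaction with acetaldehyde (LiCl, DBU, MeCN) should then build the (E)-2-methylbut-2-enoate on O1.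

## Further compounds

F1 | step 1 | (2S,3R,5S)-2-(hydroxymethyl)-2-methyl-3,5-di(prop-1-en-2-yl)cyclohexan-1-one | C=C(C)[C@@H]1CC(=O)[C@](C)(CO)[C@H](C1)C(C)=C
F2 | step 1 | (1S,2R,4S)-1-methyl-6-oxo-2,4-di(prop-1-en-2-yl)cyclohexane-1-carbaldehyde | C=C(C)[C@@H]1CC(=O)[C@](C)(C=O)[C@H](C1)C(C)=C
F3 | step 5 | 5βH,7αH,10α-eudesma-3,11-diene-1α,2β,9β-triol (C2 epimer of 13) | C=C(C)[C@@H]1C[C@H](O)[C@@]2(C)[C@H](C1)C(C)=C[C@@H](O)[C@@H]2O
F4 | step 5 | 1α,9β-dihydroxy-5βH,7αH,10α-eudesma-3,11-dien-2-one | C=C(C)[C@@H]1C[C@H](O)[C@@]2(C)[C@H](C1)C(C)=CC(=O)[C@@H]2O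
F5 | step 9 | 1α-(triethylsilyloxy)-5βH,7αH,10α-eudesma-3,11-diene-2α,9β-diol | C=C(C)[C@@H]1C[C@H](O)[C@@]2(C)[C@H](C1)C(C)=C[C@H](O)[C@@H]2O[Si](CC)(CC)CC
F6 | step 9 | 2α,9β-diacetoxy-1α-(triethylsilyloxy)-5βH,7αH,10α-eudesma-3,11-diene | C=C(C)[C@@H]1C[C@H](OC(C)=O)[C@@]2(C)[C@H](C1)C(C)=C[C@H](OC(C)=O)[C@@H]2O[Si](CC)(CC)CC
F7 | step 11 | 2α,9β-diacetoxy-5βH,7αH,10α-eudesma-3,11-dien-1-one | C=C(C)[C@@H]1C[C@H](OC(C)=O)[C@@]2(C)[C@H](C1)C(C)=C[C@H](OC(C)=O)C2=O
F8 | step 11 | oxime of F7 (hydroxyl anti to C10) | C=C(C)[C@@H]1C[C@H](OC(C)=O)[C@@]2(C)[C@H](C1)C(C)=C[C@H](OC(C)=O)/C2=N\O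
F9 | step 11 | 2α,9β,14-triacetoxy-5βH,7αH,10α-eudesma-3,11-dien-1-one O-acetyl oxime | C=C(C)[C@@H]1C[C@H](OC(C)=O)[C@@]2(COC(C)=O)[C@H](C1)C(C)=C[C@H](OC(C)=O)/C2=N\OC(C)=O
F10 | step 11 | 2α,9β,14-triacetoxy-5βH,7αH,10α-eudesma-3,11-dien-1-one | C=C(C)[C@@H]1C[C@H](OC(C)=O)[C@@]2(COC(C)=O)[C@H](C1)C(C)=C[C@H](OC(C)=O)C2=O
F11 | step 11 | 2α,9β,14-triacetoxy-5βH,7αH,10α-eudesma-3,11-dien-1α-ol | C=C(C)[C@@H]1C[C@H](OC(C)=O)[C@@]2(COC(C)=O)[C@H](C1)C(C)=C[C@H](OC(C)=O)[C@@H]2O
F12 | step 12 | 5βH,7αH,10α-eudesma-3,11-diene-1α,2α,9β,14-tetraol | C=C(C)[C@@H]1C[C@H](O)[C@@]2(CO)[C@H](C1)C(C)=C[C@H](O)[C@@H]2O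
F13 | step 12 | 14-(tert-butyldimethylsilyloxy)-5βH,7αH,10α-eudesma-3,11-diene-1α,2α,9β-triol | C=C(C)[C@@H]1C[C@H](O)[C@@]2(CO[Si](C)(C)C(C)(C)C)[C@H](C1)C(C)=C[C@H](O)[C@@H]2O
F14 | step 12 | 1α,2α-O-(1-methoxyethylidene) orthoester of F13 | C=C(C)[C@@H]1C[C@H](O)[C@@]2(CO[Si](C)(C)C(C)(C)C)[C@H](C1)C(C)=C[C@@H]3OC(C)(OC)O[C@H]23
F15 | step 12 | 9β-acetate of F14 | C=C(C)[C@@H]1C[C@H](OC(C)=O)[C@@]2(CO[Si](C)(C)C(C)(C)C)[C@H](C1)C(C)=C[C@@H]3OC(C)(OC)O[C@H]23
F16 | step 14 | 2α,9β-diacetoxy-14-(tert-butyldimethylsilyloxy)-5βH,7αH,10α-eudesma-3,11-dien-1α-yl 2-(diethoxyphosphoryl)propanoate | C=C(C)[C@@H]1C[C@H](OC(C)=O)[C@@]2(CO[Si](C)(C)C(C)(C)C)[C@H](C1)C(C)=C[C@H](OC(C)=O)[C@@H]2OC(=O)C(C)P(=O)(OCC)OCC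
A1 | alternative 1 | cis-fused endo adduct, methyl 1-(tert-butyldimethylsilyloxy)-5,8-dioxo-4,4a,5,8-tetrahydronaphthalene-8a(1H)-carboxylate | C1=C[C@H](O[Si](C)(C)C(C)(C)C)[C@@]2(C(=O)OC)[C@@H](C1)C(=O)C=CC2=O
A2 | alternative 1 | methyl 3,6-dioxocyclohexa-1,4-diene-1-carboxylate | COC(=O)C1=CC(=O)C=CC1=O
A3 | alternative 1 | (E)-1-(tert-butyldimethylsilyloxy)buta-1,3-diene | C=C/C=C/O[Si](C)(C)C(C)(C)C
A4 | alternative 2 | trans-decalin with bridged O9–C11 lactone, 1,2-acetonide and 14-O-silyl group | O=C4[C@@H]1C[C@H](O4)[C@@]2(CO[Si](C)(C)C(C)(C)C)[C@H](C1)C(C)=C[C@@H]3OC(C)(C)O[C@@H]32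
A5 | alternative 2 | ring A methyl propanoate carrying the C8–C9 epoxide on C10, 1,2-acetonide and 14-O-silyl group | COC(=O)CC[C@@H]1C(C)=C[C@@H]2OC(C)(C)O[C@@H]2[C@@]1(CO[Si](C)(C)C(C)(C)C)[C@@H]3CO3
A6 | alternative 3 | eudesma-3,11-diene with C5, C7 and C10 as in 25 | C=C(C)[C@@H]1CC[C@@]2(C)[C@H](C1)C(C)=CCC2
A7 | alternative 3 | (2E,6E)-farnesyl diphosphate | CC(C)=CCC/C(C)=C/CC/C(C)=C/COP(=O)(O)OP(=O)(O)O
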